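**Plan**
- Retrosynthesis: cut C10–C20 of the 19,20-lactone first (carboxyl-tethered radical addition), then C9–O of the spiro ether (phenol oxidation), C9–C11 (Negishi coupling), C1–C10 of ring A (Friedel–Crafts), and C3–C4 and C4–C5 (allylation, arylation).
- Enabling feature: C6 and C9 are para oxygenated carbons of ring B, so ring B is a masked methylhydroquinone; in its spiro dienone C10 is the β-carbon of the C6 enone and lies under the axial C19 carboxyl on C4.
- Forward order: C4 is built, ring A is closed onto aromatic ring B, the C11–C16 hydroxy lactone is joined, dearomatisation closes the spiro tetrahydrofuran, the key step closes the δ-lactone, and two hydride reductions finish.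
- Stereochemistry: C4 by catalytic asymmetric α-allylation; C13 from (R)-malic acid by retentive alkylation of its dioxolanone; C9 in the spirocyclisation, with separation of epimers; C10 by the tether and C5 by hydrogen transfer to the open α face; C8 and C6 by face-selective hydride delivery.

Key step: step 23

Assumption: locants follow labdane numbering (C17 on C8, C18 and C19 on C4, C20 on C10, side chain C11–C16), and the (R)-antipode of the phosphoric acid in step 3 is assigned by analogy with 2-phenylpropanal; the other antipode is taken if the sense proves opposite.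

**Route**

Step 1
Reactants: 1 1-bromo-2-methoxy-4-methylbenzene; 2 tert-butyl propanoate
Product: 3 tert-butyl 2-(2-methoxy-4-methylphenyl)propanoate (racemic)
Conditions: LiN(SiMe3)2 (2.3 equiv), Pd(OAc)2 (3 mol%), 2-(di-tert-butylphosphino)-2'-(N,N-dimethylamino)biphenyl (6 mol%), PhMe, rt → 60 °C
Reagents that add atoms: none
Why: Palladium-catalysed α-arylation of the lithium ester enolate (Buchwald–Hartwig type) forms C4–C5, the tert-butyl ester and the bulky phosphine suppressing Claisen condensation and diarylation, and the racemic centre is reset in step 3.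

Step 2
Reactants: 3 tert-butyl 2-(2-methoxy-4-methylphenyl)propanoate
Product: 4 2-(2-methoxy-4-methylphenyl)propanal (racemic)
Conditions: i-Bu2AlH (1.15 equiv), PhMe, −78 °C; aq Rochelle salt
Reagents that add atoms: none
Why: Partial ester reduction stops at the aldehyde because the tetrahedral aluminate survives at −78 °C.

Step 3
Reactants: 4 2-(2-methoxy-4-methylphenyl)propanal; 5 allyl alcohol
Product: 6 (S)-2-(2-methoxy-4-methylphenyl)-2-methylpent-4-enal
Conditions: Pd(PPh3)4 (3 mol%), (R)-TRIP [(R)-3,3'-bis(2,4,6-triisopropylphenyl)-1,1'-binaphthyl-2,2'-diyl hydrogen phosphate] (3 mol%), Ph2CHNH2 (40 mol%), 5 Å molecular sieves, PhMe, 40 °C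
Reagents that add atoms: none
Why: Tsuji–Trost α-allylation of the transient enamine under combined amine, chiral phosphoric acid and zerovalent palladium catalysis (asymmetric counteranion-directed catalysis) converts the racemic α-branched aldehyde into the quaternary (S) centre C4, the chiral phosphate paired with the π-allyl palladium cation selecting the enamine face.

Step 4
Reactants: 6 (S)-2-(2-methoxy-4-methylphenyl)-2-methylpent-4-enal
Product: 7 (S)-2-(2-methoxy-4-methylphenyl)-2-methylpent-4-enoic acid
Conditions: NaClO2, NaH2PO4, 2-methyl-2-butene, t-BuOH/H2O, 0 °C → rt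
Reagents that add atoms: sodium chlorite, [Na+].[O-]Cl=O
Why: Pinnick oxidation with a hypochlorite scavenger oxidises the hindered aldehyde without touching the alkene, the arene or the quaternary centre.

Step 5
Reactants: 7 (S)-2-(2-methoxy-4-methylphenyl)-2-methylpent-4-enoic acid
Product: 8 methyl (S)-2-(2-methoxy-4-methylphenyl)-2-methylpent-4-enoate
Conditions: MeI, K2CO3, DMF, rt
Reagents that add atoms: iodomethane, CI
Why: SN2 O-alkylation of the potassium carboxylate esterifies the hindered acid without acyl activation.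

Step 6
Reactants: 8 methyl (S)-2-(2-methoxy-4-methylphenyl)-2-methylpent-4-enoate
Product: 9 methyl (S)-5-hydroxy-2-(2-methoxy-4-methylphenyl)-2-methylpentanoate
Conditions: 9-BBN (1.5 equiv), THF, 0 °C → rt; then 3 M aq NaOAc, 30% H2O2, 0 °C → rt
Reagents that add atoms: hydrogen peroxide, OO
Why: Anti-Markovnikov hydroboration–oxidation gives the primary alcohol at C1, the buffered work-up avoiding δ-lactonisation onto the hindered ester.

Step 7
Reactants: 9 methyl (S)-5-hydroxy-2-(2-methoxy-4-methylphenyl)-2-methylpentanoate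
Product: 10 (S)-5-methoxy-4-(2-methoxy-4-methylphenyl)-4-methyl-5-oxopentanoic acid
Conditions: TEMPO (0.2 equiv), PhI(OAc)2 (2.4 equiv), MeCN/H2O (1:1), rt
Reagents that add atoms: water, O
Why: Oxoammonium oxidation (TEMPO/PhI(OAc)2) in aqueous acetonitrile takes the primary alcohol through the aldehyde hydrate to the acid.

Step 8
Reactants: 10 (S)-5-methoxy-4-(2-methoxy-4-methylphenyl)-4-methyl-5-oxopentanoic acid
Product: 11 methyl (S)-8-methoxy-1,6-dimethyl-4-oxo-1,2,3,4-tetrahydronaphthalene-1-carboxylate
Conditions: P2O5/MeSO3H (1:10 w/w, Eaton's reagent), 0.05 M, 50 °C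
Reagents that add atoms: none
Why: Intramolecular Friedel–Crafts acylation closes ring A at C10, the only position that gives a six-membered ketone, as in the cyclisation of 4-(2-methoxyphenyl)butanoic acids to 5-methoxy-1-tetralones, while the C19 methyl ester is not ionised.

Step 9
Reactants: 11 methyl (S)-8-methoxy-1,6-dimethyl-4-oxo-1,2,3,4-tetrahydronaphthalene-1-carboxylate
Product: 12 methyl (S)-8-methoxy-1,6-dimethyl-1,2,3,4-tetrahydronaphthalene-1-carboxylate
Conditions: Et3SiH (3 equiv), CF3CO2H, rt → 50 °C
Reagents that add atoms: none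
Why: Ionic hydrogenation (Kursanov–Parnes) removes the aryl ketone oxygen through the benzylic cation while ester and aryl ether survive.

Step 10
Reactants: 12 methyl (S)-8-methoxy-1,6-dimethyl-1,2,3,4-tetrahydronaphthalene-1-carboxylate
Product: 13 methyl (S)-5-bromo-8-methoxy-1,6-dimethyl-1,2,3,4-tetrahydronaphthalene-1-carboxylate
Conditions: N-bromosuccinimide (1.05 equiv), MeCN, 0 °C → rt, dark
Reagents that add atoms: N-bromosuccinimide, O=C1CCC(=O)N1Br
Why: Electrophilic aromatic bromination occurs para to the methoxy group at C9, which is also ortho to two alkyl groups, and the polar medium excludes benzylic radical bromination.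

Step 11
Reactants: 13 methyl (S)-5-bromo-8-methoxy-1,6-dimethyl-1,2,3,4-tetrahydronaphthalene-1-carboxylate
Product: 15 (S)-6-bromo-2a,7-dimethyl-2a,3,4,5-tetrahydro-2H-naphtho[1,8-bc]furan-2-one (aryl lactone between O6 and C19), via phenol acid 14 (not isolated)
Conditions: BBr3 (4 equiv), CH2Cl2, −78 °C → rt; H2O; then TsOH·H2O (5 mol%), PhMe, 80 °C
Reagents that add atoms: none
Why: BBr3 cleaves both the aryl methyl ether and the methyl ester (bromide SN2 at methyl), and the peri C6 phenol then lactonises with the C19 acid under acid catalysis, so one aryl lactone masks both functions, which could not coexist free, through the cross-coupling.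

Step 12
Reactants: 16 (R)-malic acid; 17 pivalaldehyde
Product: 18 2-[(2R,4R)-2-tert-butyl-5-oxo-1,3-dioxolan-4-yl]acetic acid
Conditions: TsOH·H2O (catalytic), H2SO4 (catalytic), pentane, reflux, Dean–Stark; recrystallisation
Reagents that add atoms: none
Why: Acid-catalysed acetalisation of the α-hydroxy acid under water removal (Seebach self-regeneration of stereocentres) gives the crystalline cis-dioxolanone as the thermodynamic product, the acetal centre being set by equilibration cis to the side chain.

Step 13
Reactants: 18 2-[(2R,4R)-2-tert-butyl-5-oxo-1,3-dioxolan-4-yl]acetic acid; 19 allyl bromide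
Product: 20 2-[(2R,4R)-2-tert-butyl-5-oxo-4-(prop-2-en-1-yl)-1,3-dioxolan-4-yl]acetic acid
Conditions: LiN(SiMe3)2 (2.2 equiv), THF, −78 °C; then allyl bromide, −78 → −30 °C
Reagents that add atoms: none
Why: Alkylation of the carboxylate–enolate dianion occurs trans to the tert-butyl group, so allyl replaces hydrogen with retention and fixes the future C13.

Step 14
Reactants: 20 2-[(2R,4R)-2-tert-butyl-5-oxo-4-(prop-2-en-1-yl)-1,3-dioxolan-4-yl]acetic acid
Product: 22 (2R,5R)-2-tert-butyl-5-(2-hydroxyethyl)-5-(prop-2-en-1-yl)-1,3-dioxolan-4-one, via mixed carbonic anhydride 21 (not isolated)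
Conditions: i-BuOCOCl (1.1 equiv), N-methylmorpholine (1.1 equiv), THF, −15 °C; then NaBH4 (2.5 equiv), H2O, 0 °C
Reagents that add atoms: none
Why: Borohydride reduction of the mixed carbonic anhydride is selective for the activated carboxyl over the alkene and the hindered dioxolanone.

Step 15
Reactants: 22 (2R,5R)-2-tert-butyl-5-(2-hydroxyethyl)-5-(prop-2-en-1-yl)-1,3-dioxolan-4-one
Product: 23 (2R,5R)-2-tert-butyl-5-(2-iodoethyl)-5-(prop-2-en-1-yl)-1,3-dioxolan-4-one
Conditions: I2 (1.3 equiv), PPh3 (1.3 equiv), imidazole (1.5 equiv), CH2Cl2, 0 °C → rt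
Reagents that add atoms: iodine, II
Why: Appel-type iodination substitutes the primary hydroxyl by SN2 on the alkoxyphosphonium ion before it can lactonise.

Step 16
Reactants: 23 (2R,5R)-2-tert-butyl-5-(2-iodoethyl)-5-(prop-2-en-1-yl)-1,3-dioxolan-4-one
Product: 24 2-[(2R,4R)-2-tert-butyl-4-(2-iodoethyl)-5-oxo-1,3-dioxolan-4-yl]acetaldehyde
Conditions: O3, CH2Cl2, −78 °C (indicator end point); then PPh3, −78 → 0 °C
Reagents that add atoms: ozone, [O-][O+]=O
Why: Ozonolysis cleaves the terminal alkene far faster than ozone oxidises a primary iodide at −78 °C, and PPh3 reduces the ozonide to the aldehyde.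

Step 17
Reactants: 24 2-[(2R,4R)-2-tert-butyl-4-(2-iodoethyl)-5-oxo-1,3-dioxolan-4-yl]acetaldehyde
Product: 26 (R)-3-hydroxy-3-(2-iodoethyl)oxolan-2-one, via hydroxyethyl dioxolanone 25 (not isolated)
Conditions: NaBH4 (1.0 equiv), MeOH, −20 °C; AcOH; then TsOH·H2O (10 mol%), CH2Cl2, rt
Reagents that add atoms: none
Why: Aldehyde reduction and acid-catalysed translactonisation (5-exo-trig attack of the new hydroxyl on the dioxolanone carbonyl) release pivalaldehyde and the tertiary alcohol with C13 untouched, and because the other arm is already an iodide the degenerate translactonisation that would racemise a bis(hydroxyethyl) lactone cannot occur.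

Step 18
Reactants: 26 (R)-3-hydroxy-3-(2-iodoethyl)oxolan-2-one; 15 (S)-6-bromo-2a,7-dimethyl-2a,3,4,5-tetrahydro-2H-naphtho[1,8-bc]furan-2-one
Product: 28 (2aS)-6-{2-[(3S)-3-hydroxy-2-oxooxolan-3-yl]ethyl}-2a,7-dimethyl-2a,3,4,5-tetrahydro-2H-naphtho[1,8-bc]furan-2-one, via alkylzinc iodide 27 (not isolated)
Conditions: Zn dust (3 equiv), I2 (5 mol%), DMF, rt; then 15 (0.8 equiv), Pd2(dba)3 (2.5 mol%), SPhos (10 mol%), 50 °C
Reagents that add atoms: none
Why: Zinc insertion into the primary iodide and Negishi coupling with a bulky biarylphosphine palladium catalyst form C9–C11 at the di-ortho-substituted bromide, the lactones being inert to the alkylzinc and the tertiary hydroxyl no more acidic than the carbamate N–H tolerated in amino-acid-derived zinc reagents.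

Step 19
Reactants: 28 (2aS)-6-{2-[(3S)-3-hydroxy-2-oxooxolan-3-yl]ethyl}-2a,7-dimethyl-2a,3,4,5-tetrahydro-2H-naphtho[1,8-bc]furan-2-one
Product: 30 2-(trimethylsilyl)ethyl (4S,9R,13S)-9,13-epoxy-6-oxolabda-5(10),7-dien-16,15-olid-19-oate (spiro dienone), via phenol ester 29 (not isolated)
Conditions: Me3SiCH2CH2OH (1.3 equiv), n-BuLi (1.2 equiv), THF, −40 → −20 °C; then (CF3)2CHOH, PhI(OAc)2 (1.15 equiv), 0 °C; chromatography
Reagents that add atoms: 2-(trimethylsilyl)ethanol, C[Si](C)(C)CCO
Why: Alkoxide acyl substitution opens the strained aryl lactone to the C6 phenoxide and the C19 ester, and oxidation of the phenol with trivalent iodine then lets the tertiary C13 hydroxyl attack the para carbon C9 (5-exo spiroetherification) to give the quinol ether dienone; C9 is too far from C4 and C13 for substrate control, so both epimers are expected and the (9R) epimer is isolated by chromatography.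

Step 20
Reactants: 30 2-(trimethylsilyl)ethyl (4S,9R,13S)-9,13-epoxy-6-oxolabda-5(10),7-dien-16,15-olid-19-oate
Product: 31 (4S,9R,13S)-9,13-epoxy-6-oxolabda-5(10),7-dien-16,15-olid-19-oic acid
Conditions: Bu4NF (1.5 equiv), THF, 0 °C → rt; aq NH4Cl, pH 4
Reagents that add atoms: none
Why: Fluoride attacks silicon and the ester fragments with loss of ethylene, which frees the hindered C19 acid without attack at carbonyl, and prompt acidification prevents conjugate addition of the carboxylate to the dienone.

Step 21
Reactants: 31 (4S,9R,13S)-9,13-epoxy-6-oxolabda-5(10),7-dien-16,15-olid-19-oic acid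
Product: 32 chloromethyl (4S,9R,13S)-9,13-epoxy-6-oxolabda-5(10),7-dien-16,15-olid-19-oate
Conditions: ClCH2OSO2Cl (1.3 equiv), NaHCO3 (4 equiv), Bu4NHSO4 (0.1 equiv), CH2Cl2/H2O, rt
Reagents that add atoms: chloromethyl chlorosulfate, ClCOS(=O)(=O)Cl
Why: Phase-transfer O-alkylation of the carboxylate at the methylene of chloromethyl chlorosulfate, chlorosulfate being the leaving group, is the standard route to chloromethyl esters of hindered acids.

Step 22
Reactants: 32 chloromethyl (4S,9R,13S)-9,13-epoxy-6-oxolabda-5(10),7-dien-16,15-olid-19-oate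
Product: 33 iodomethyl (4S,9R,13S)-9,13-epoxy-6-oxolabda-5(10),7-dien-16,15-olid-19-oate
Conditions: NaI (3 equiv), acetone, rt, dark
Reagents that add atoms: sodium iodide, [Na+].[I-]
Why: Finkelstein exchange, driven by precipitation of NaCl, installs the weak carbon–iodine bond needed for radical generation.

Step 23
Reactants: 33 iodomethyl (4S,9R,13S)-9,13-epoxy-6-oxolabda-5(10),7-dien-16,15-olid-19-oate
Product: 34 (4S,5R,9R,10S,13S)-9,13-epoxy-6-oxolabd-7-ene-19,20:16,15-diolide (pentacyclic 7-en-6-one)
Conditions: (Me3Si)3SiH (1.5 equiv) and 1,1'-azobis(cyclohexanecarbonitrile) (0.3 equiv) in PhMe added over 10 h by syringe pump to 33 in PhMe (0.002 M), 110 °C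
Reagents that add atoms: none
Why: Proposed new method: iodine abstraction by the silyl radical gives the nucleophilic acyloxymethyl radical at C20, which adds to C10, the β-carbon of the C5=C10–C6=O enone, and the resulting C5 α-keto radical takes hydrogen from the silane to carry the chain; the closest known reaction type is the intramolecular Giese addition of α-acyloxyalkyl radicals to β,β-disubstituted enones, and acyloxymethyl iodides are known radical precursors in intermolecular Giese additions, but an ester tether of this kind has not been used. The δ-lactone closes 6-endo-trig, the mode expected when the tether sits on the α-carbon of the acceptor, because the 5-exo site C5 is polarity-mismatched and fully substituted, and C8 of the second enone cannot be reached. C10 is controlled by the tether: C20 can only arrive on the face of the pseudoaxial C19 carboxyl fixed by C4, which gives the 1,3-diaxial lactone bridge on the β face, anti to O9. C5 is set when the α-keto radical takes hydrogen on the open α face, the β face being covered by the new bridge, and it stays correctable by enolisation toward the trans-fused ketone. The step needs cyclisation to outrun reduction of the uncyclised radical, which must first reach the minor s-trans ester rotamer; high dilution, 110 °C and slow addition of the slow hydrogen donor (Me3Si)3SiH are chosen to secure this.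

Step 24
Reactants: 34 (4S,5R,9R,10S,13S)-9,13-epoxy-6-oxolabd-7-ene-19,20:16,15-diolide
Product: 35 (4S,5R,8R,9R,10S,13S)-9,13-epoxy-6-oxolabdane-19,20:16,15-diolide
Conditions: [(Ph3P)CuH]6 (0.4 equiv), PhH (moist), rt; aq NH4Cl
Reagents that add atoms: none
Why: Copper hydride conjugate reduction is selective for the enone over both lactones, and hydride should add axially to the β face of C8, anti to the pseudoaxial C9–O bond through a chair-like enolate, which places C17 equatorial (8R).

Step 25
Reactants: 35 (4S,5R,8R,9R,10S,13S)-9,13-epoxy-6-oxolabdane-19,20:16,15-diolide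
Product: 36 (4S,5R,6R,8R,9R,10S,13S)-9,13-epoxy-6-hydroxylabdane-19,20:16,15-diolide (CNP0393616.1)
Conditions: LiBH(s-Bu)3 (1.2 equiv), THF, −78 °C; AcOH quench at −78 °C
Reagents that add atoms: none
Why: The bulky hydride attacks the C6 ketone from the α face (equatorial attack), the β face being blocked by the 1,3-diaxial C19/C20 lactone bridge, to give the axial 6β-alcohol (6R), and the cold acidic quench keeps the alkoxide from translactonising onto C19.

**Compound list**

1 | 1-bromo-2-methoxy-4-methylbenzene | Cc1ccc(Br)c(OC)c1 | starting material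
2 | tert-butyl propanoate | CCC(=O)OC(C)(C)C | starting material
3 | tert-butyl 2-(2-methoxy-4-methylphenyl)propanoate (racemic) | CC(C(=O)OC(C)(C)C)c1ccc(C)cc1OC | intermediate
4 | 2-(2-methoxy-4-methylphenyl)propanal (racemic) | CC(C=O)c1ccc(C)cc1OC | intermediate
5 | allyl alcohol (prop-2-en-1-ol) | C=CCO | starting material
6 | (S)-2-(2-methoxy-4-methylphenyl)-2-methylpent-4-enal | C=CC[C@](c1ccc(C)cc1OC)(C)C=O | intermediate
7 | (S)-2-(2-methoxy-4-methylphenyl)-2-methylpent-4-enoic acid | C=CC[C@](c1ccc(C)cc1OC)(C)C(=O)O | intermediate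
8 | methyl (S)-2-(2-methoxy-4-methylphenyl)-2-methylpent-4-enoate | C=CC[C@](c1ccc(C)cc1OC)(C)C(=O)OC | intermediate
9 | methyl (S)-5-hydroxy-2-(2-methoxy-4-methylphenyl)-2-methylpentanoate | OCCC[C@](c1ccc(C)cc1OC)(C)C(=O)OC | intermediate
10 | (S)-5-methoxy-4-(2-methoxy-4-methylphenyl)-4-methyl-5-oxopentanoic acid | OC(=O)CC[C@](c1ccc(C)cc1OC)(C)C(=O)OC | intermediate
11 | methyl (S)-8-methoxy-1,6-dimethyl-4-oxo-1,2,3,4-tetrahydronaphthalene-1-carboxylate | C[C@]1(C(=O)OC)CCC(=O)c2cc(C)cc(OC)c12 | intermediate
12 | methyl (S)-8-methoxy-1,6-dimethyl-1,2,3,4-tetrahydronaphthalene-1-carboxylate | C[C@]1(C(=O)OC)CCCc2cc(C)cc(OC)c12 | intermediate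
13 | methyl (S)-5-bromo-8-methoxy-1,6-dimethyl-1,2,3,4-tetrahydronaphthalene-1-carboxylate | C[C@]1(C(=O)OC)CCCc2c(Br)c(C)cc(OC)c12 | intermediate
14 | (S)-5-bromo-8-hydroxy-1,6-dimethyl-1,2,3,4-tetrahydronaphthalene-1-carboxylic acid (phenol acid, not isolated) | C[C@]1(C(=O)O)CCCc2c(Br)c(C)cc(O)c12 | intermediate
15 | (S)-6-bromo-2a,7-dimethyl-2a,3,4,5-tetrahydro-2H-naphtho[1,8-bc]furan-2-one (aryl lactone O6–C19) | C[C@@]12CCCc3c(Br)c(C)cc(OC1=O)c23 | intermediate
16 | (R)-malic acid | OC(=O)C[C@@H](O)C(=O)O | starting material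
17 | pivalaldehyde (2,2-dimethylpropanal) | CC(C)(C)C=O | starting material
18 | 2-[(2R,4R)-2-tert-butyl-5-oxo-1,3-dioxolan-4-yl]acetic acid | OC(=O)C[C@H]1O[C@@H](C(C)(C)C)OC1=O | intermediate
19 | allyl bromide | C=CCBr | starting material
20 | 2-[(2R,4R)-2-tert-butyl-5-oxo-4-(prop-2-en-1-yl)-1,3-dioxolan-4-yl]acetic acid | OC(=O)C[C@@]1(CC=C)O[C@@H](C(C)(C)C)OC1=O | intermediate
21 | isobutyl carbonic anhydride of 20 (mixed carbonic anhydride, not isolated) | CC(C)COC(=O)OC(=O)C[C@@]1(CC=C)O[C@@H](C(C)(C)C)OC1=O | intermediate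
22 | (2R,5R)-2-tert-butyl-5-(2-hydroxyethyl)-5-(prop-2-en-1-yl)-1,3-dioxolan-4-one | OCC[C@@]1(CC=C)O[C@@H](C(C)(C)C)OC1=O | intermediate
23 | (2R,5R)-2-tert-butyl-5-(2-iodoethyl)-5-(prop-2-en-1-yl)-1,3-dioxolan-4-one | ICC[C@@]1(CC=C)O[C@@H](C(C)(C)C)OC1=O | intermediate
24 | 2-[(2R,4R)-2-tert-butyl-4-(2-iodoethyl)-5-oxo-1,3-dioxolan-4-yl]acetaldehyde | ICC[C@@]1(CC=O)O[C@@H](C(C)(C)C)OC1=O | intermediate
25 | (2R,5R)-2-tert-butyl-5-(2-hydroxyethyl)-5-(2-iodoethyl)-1,3-dioxolan-4-one (not isolated) | ICC[C@@]1(CCO)O[C@@H](C(C)(C)C)OC1=O | intermediate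
26 | (R)-3-hydroxy-3-(2-iodoethyl)oxolan-2-one | O[C@@]1(CCI)CCOC1=O | intermediate
27 | {2-[(3R)-3-hydroxy-2-oxooxolan-3-yl]ethyl}zinc iodide (not isolated) | O[C@@]1(CC[Zn]I)CCOC1=O | intermediate
28 | (2aS)-6-{2-[(3S)-3-hydroxy-2-oxooxolan-3-yl]ethyl}-2a,7-dimethyl-2a,3,4,5-tetrahydro-2H-naphtho[1,8-bc]furan-2-one | C[C@@]12CCCc3c(CC[C@]4(O)CCOC4=O)c(C)cc(OC1=O)c23 | intermediate
29 | 2-(trimethylsilyl)ethyl (S)-8-hydroxy-5-{2-[(3S)-3-hydroxy-2-oxooxolan-3-yl]ethyl}-1,6-dimethyl-1,2,3,4-tetrahydronaphthalene-1-carboxylate (phenol ester, not isolated) | C[C@]1(C(=O)OCC[Si](C)(C)C)CCCc2c(CC[C@]3(O)CCOC3=O)c(C)cc(O)c12 | intermediate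
30 | 2-(trimethylsilyl)ethyl (4S,9R,13S)-9,13-epoxy-6-oxolabda-5(10),7-dien-16,15-olid-19-oate (spiro dienone) | CC1=CC(=O)C2=C(CCC[C@]2(C)C(=O)OCC[Si](C)(C)C)[C@@]13CC[C@@]4(CCOC4=O)O3 | intermediate
31 | (4S,9R,13S)-9,13-epoxy-6-oxolabda-5(10),7-dien-16,15-olid-19-oic acid | CC1=CC(=O)C2=C(CCC[C@]2(C)C(=O)O)[C@@]13CC[C@@]4(CCOC4=O)O3 | intermediate
32 | chloromethyl (4S,9R,13S)-9,13-epoxy-6-oxolabda-5(10),7-dien-16,15-olid-19-oate | CC1=CC(=O)C2=C(CCC[C@]2(C)C(=O)OCCl)[C@@]13CC[C@@]4(CCOC4=O)O3 | intermediate
33 | iodomethyl (4S,9R,13S)-9,13-epoxy-6-oxolabda-5(10),7-dien-16,15-olid-19-oate (key-step precursor) | CC1=CC(=O)C2=C(CCC[C@]2(C)C(=O)OCI)[C@@]13CC[C@@]4(CCOC4=O)O3 | intermediate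
34 | (4S,5R,9R,10S,13S)-9,13-epoxy-6-oxolabd-7-ene-19,20:16,15-diolide (key-step product) | CC1=CC(=O)[C@@H]2[C@]3(CCC[C@]2(C)C(=O)OC3)[C@@]14CC[C@@]5(CCOC5=O)O4 | intermediate
35 | (4S,5R,8R,9R,10S,13S)-9,13-epoxy-6-oxolabdane-19,20:16,15-diolide | C[C@@H]1CC(=O)[C@@H]2[C@]3(CCC[C@]2(C)C(=O)OC3)[C@@]12CC[C@@]1(CCOC1=O)O2 | intermediate
36 | (4S,5R,6R,8R,9R,10S,13S)-9,13-epoxy-6-hydroxylabdane-19,20:16,15-diolide (CNP0393616.1) | C[C@@H]1C[C@@H](O)[C@@H]2[C@]3(CCC[C@]2(C)C(=O)OC3)[C@@]12CC[C@@]1(CCOC1=O)O2 | target

**Step count**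

Total: 25 steps. Longest linear sequence: 19 steps (steps 1–11, then 18–25); the side chain takes steps 12–17.

**Steps most likely to fail**

1. Step 23. The acyloxymethyl radical may take hydrogen from the silane before the ester reaches the s-trans rotamer from which C20 can touch C10, so that reduction outruns ring closure. The fallback gives up the tether and uses known reactions only; it sets out from 30 and comes back at 35. Conjugate reduction of 30 with [(Ph3P)CuH]6 should touch only the trisubstituted C7=C8 enone and give the 2-(trimethylsilyl)ethyl (4S,8R,9R,13S)-9,13-epoxy-6-oxolabd-5(10)-en-16,15-olid-19-oate F1. Benzophenone-sensitised photoaddition of methanol, the classical conjugate addition of the hydroxymethyl radical to enones, then places CH2OH on C10 of the one remaining enone, anti to the C9–O bond, and gives the 20-hydroxy ketone ester F2. TsOH-catalysed lactonisation of the 1,3-diaxial C20 hydroxyl onto the C19 ester gives 35. Facial control at C8 and C10 is weaker here than in the tethered route.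

2. Step 19. The C13 hydroxyl may attack either face of C9 without discrimination, so that about half of the material would end in the wrong spiro configuration. The fallback replaces absent substrate control by reagent control and a recycling loop; it sets out from 28 and comes back at 30. Phenol ester 29 is oxidised with a chiral C2-symmetric aryl iodide catalyst (a lactamide-substituted 2-iodoresorcinol ether) and mCPBA in place of PhI(OAc)2, each antipode of the catalyst being tried. Whatever (9S)-epimer of the spiro dienone F3 still forms is cleaved at C9–O with Zn/AcOH (reductive rearomatisation of a quinol ether) back to 29 and oxidised again.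

3. Step 24. Hydride may be delivered to the α face of C8 if the 1,3-diaxial C20 methylene diverts the copper hydride, which would leave the 8-epimer with an axial methyl. The fallback reverses the order of the two reductions and uses a directing group; it sets out from 34 and comes back at 36. Luche reduction of 34 (NaBH4, CeCl3·7H2O, MeOH, −78 °C) from the open α face gives the 6β-allylic alcohol F4. Hydroxyl-directed hydrogenation with [Ir(cod)(PCy3)(py)]PF6 and H2 in CH2Cl2 then delivers hydrogen to the β face of C7=C8, syn to the axial 6β-hydroxyl, and gives 36 directly.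

**Further compounds**

F1 | step 23 | 2-(trimethylsilyl)ethyl (4S,8R,9R,13S)-9,13-epoxy-6-oxolabd-5(10)-en-16,15-olid-19-oate | C[C@@H]1CC(=O)C2=C(CCC[C@]2(C)C(=O)OCC[Si](C)(C)C)[C@@]13CC[C@@]4(CCOC4=O)O3
F2 | step 23 | 2-(trimethylsilyl)ethyl (4S,5R,8R,9R,10S,13S)-9,13-epoxy-20-hydroxy-6-oxolabdan-16,15-olid-19-oate | C[C@@H]1CC(=O)[C@@H]2[C@](CO)(CCC[C@]2(C)C(=O)OCC[Si](C)(C)C)[C@@]13CC[C@@]4(CCOC4=O)O3
F3 | step 19 | 2-(trimethylsilyl)ethyl (4S,9S,13S)-9,13-epoxy-6-oxolabda-5(10),7-dien-16,15-olid-19-oate (9-epimer of 30) | CC1=CC(=O)C2=C(CCC[C@]2(C)C(=O)OCC[Si](C)(C)C)[C@]13CC[C@@]4(CCOC4=O)O3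
F4 | step 24 | (4S,5R,6R,9R,10S,13S)-9,13-epoxy-6-hydroxylabd-7-ene-19,20:16,15-diolide | CC1=C[C@@H](O)[C@@H]2[C@]3(CCC[C@]2(C)C(=O)OC3)[C@@]14CC[C@@]5(CCOC5=O)O4
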